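The constants are those of an exercise; no experiment stands behind them.

Two amounts of intermediate A and one verdict between them are asked, for one charge of starting material, run through a stirred tank (noon) and held in a closed flask (autumn).

common to all: starting material 1.0 M
- noon: one stirred flow tank at steady state, fed with the mixture as stated, mean residence time 3.0 h
- autumn: everything together in a closed stirred flask, run for 3.0 h; time 3.0 h

    intermediate B → intermediate C (k1 = 0.0026 min⁻¹)
    intermediate A → intermediate B (k2 = 0.0025 min⁻¹)
    starting material → intermediate A (k3 = 0.0033 min⁻¹)
    starting material ⇌ dormant form (K4 = 0.71, k4 = 0.0070 min⁻¹)
    intermediate C → product (k5 = 0.0087 min⁻¹)

- the set-up with the highest amount of intermediate A at the outlet or at the end, in percent of the starting material put in ("none" if the first two lie within 2 percentage points) (noon / autumn / none)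
- amount of intermediate A at the outlet or at the end, in percent of the starting material put in, noon
- amount of intermediate A at the outlet or at the end, in percent of the starting material put in, autumn

The ledger follows each mole of starting material: still free, parked as dormant form, or passed to intermediate A, which keeps part and hands the rest onward. Nothing returns from beyond intermediate A.

In the noon tank, each unit of c(starting material) at the outlet comes with 0.454 units of dormant form and 0.594 units converted. The feed therefore closes the books at c(starting material) = 0.488 M. Of the 0.290 M converted, the noon tank keeps 0.200 M as intermediate A, which is 20.0% of the starting material put in.

The autumn flask is solved at both ends and joined. Late on, starting material and dormant form behave as one pool at pre-equilibrium, and this pool drains at the leak constant, k3 times the free share of the pool: 0.00193 min⁻¹. This end covers most of the run because the pair relaxes in about 59.3 min, less than the 3.0 h of the run. At the start, the free excess of 41.5% lasts about that long and adds a head entry of 8.13% to intermediate A. Joined, the pool keeps 64.9%. The tail entry, 27.0%, is reckoned as arriving evenly and the head entry as arriving about 59.3 min in. After losses through k2, the autumn flask keeps 27.7% as intermediate A, which is 7.7 percentage points above noon, against a margin of 2 points.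

The forecast, with 20% for noon and 26.1% for autumn, lies below this autumn reckoning and concludes: “The flask wins by about 6 points”.

The simulation gives 20.0% at noon and 26.1% in autumn, so autumn holds more intermediate A, against the hand figure of 27.7% for the autumn flask. At 3.00 h, the autumn flask holds starting material 37.3% and dormant form 29.1%, together 66.4% against the 64.9% reckoned from the leak constant. For the same flask read at 8.0 h, the leak constant leaves 36.4% in the pool, and that flask holds starting material 20.8% with dormant form 18.0%.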